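At the last reading of Saturday's run, 6.00 min, the substrate stood at 39% of its charge, and from that reading I began to ask which concentration sets the order of the rate.

| setting | Saturday's | Wednesday's | delta | beta | eta | gamma | zeta |
|---|---|---|---|---|---|---|---|
| substrate | 0.0040 M | 0.0040 M | 0.0040 M | 0.010 M | 0.030 M | 0.10 M | 0.30 M |
| reagent | 0.29 M | 0.098 M | 0.196 M | 0.196 M | 0.196 M | 0.196 M | 0.196 M |
| remark | run made earlier | run made earlier |  |  |  |  |  |
| time |  |  | 30 min | 30 min | 30 min | 30 min | 30 min |

| run | time / min | bis adduct / % | substrate / % |
|---|---|---|---|
| Saturday's | 1.33 | 7 | 82 |
| Saturday's | 2.50 | 17 | 71 |
| Saturday's | 4.00 | 25 | 53 |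
| Saturday's | 5.00 | 33 | 46 |
| Saturday's | 6.00 | 35 | 39 |
| Wednesday's | 1.33 | 0 | 94 |
| Wednesday's | 2.50 | 1 | 89 |
| Wednesday's | 4.00 | 6 | 82 |
| Wednesday's | 5.00 | 6 | 78 |
| Wednesday's | 6.00 | 15 | 73 |

(readings scatter by 2 percentage points)

- [bis adduct] at the end for delta, beta, eta, gamma, zeta, in this order
- the course of these numbers from the first flask to the last (falls all the way / falls, then rises / rises, then falls / rises all the way / hardly changes)

- "hardly changes" means that all values lie within two and a half points (for a concentration: within two and a half percent of the largest)

Read as a first-order decay of substrate, Saturday's reading gave 0.157 /min. One reading with this scatter proves little, and the reagent might not matter at all, so I turned to Wednesday's run, which had a third of the reagent and gave 0.0525 /min. Dividing each by its reagent gave 0.541 /M/min and 0.535 /M/min. The two quotients lay close together, so I read the pseudo-first-order constant as proportional to the reagent, as far as these scattered readings show, and I kept their mean, 0.538 /M/min. At the reagent of the row this gave the substrate half-life, ln(2) over that constant times the reagent concentration: 6.57 min. Delta should then keep 4.22% of its substrate at the end.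

My objection was that both runs had reagent in large excess, while gamma's reagent charge was about twice its substrate and zeta's was below its substrate. Saturday's last reading left 26.0% of the substrate in neither measured form, and the bis adduct came late, so I took an intermediate to stand between them, with each bis adduct costing two reagent. On that assumption the reagent charge of the row allowed a ceiling of 0.0980 M of bis adduct. The reagent that gamma needed for complete conversion to bis adduct stood about level with its charge, and the reagent that zeta needed exceeded its charge. A second doubt stayed open: the readings stopped well before the end of the flasks, so they could not show whether the bis adduct lasted.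

The forecast gave 0.0036 M, 0.0091 M, 0.026 M, 0.066 M and 0.065 M, with the shape "rises, then falls", and it said: “The row therefore rises, then barely falls.”

The flasks gave 6.63 × 10⁻⁴ M, 0.00165 M, 0.00480 M, 0.0114 M and 0.00655 M, with the shape "rises, then falls". The shape agreed, but delta's forecast stood 5.43 times above its result.

    substrate + reagent → first product + by-product (k = 0.00853 /M/s)
    reagent + first product → bis adduct + by-product (k = 0.0399 /M/s)
    reagent + bis adduct → triple product + by-product (k = 2.68 × 10⁻⁴ /M/s)
    bis adduct → over-reaction product (k = 0.00166 /s)
    substrate + first product → side product (k = 0.0151 /M/s)

In delta, the carried half-life of 6.57 min put 4.22% of the substrate at 30.0 min, and the flask held 5.30%, while the bis adduct's half-life by turning into over-reaction product alone was 7.0 min, shorter than the time of 30 min. At the end, delta held 16.6% bis adduct and 73.8% over-reaction product. In beta, the carried constant gives 20.6% of the substrate at 15.0 min, and the flask held 23.4%.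

All runs were generated by integration for an exercise; the scatter is artificial.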